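**Retrosynthetic overview**

1. Target ⇐ cross-conjugated dienol (hydroxyl-directed hydrogenation sets C1 and C2 from C19) ⇐ dienone (Felkin–Anh 1,2-reduction sets C19).
2. Ring A is closed last: dienone ⇐ 1,6-diketone by aldol cyclodehydration C1→C2. Enabling feature: C18 is quaternary, so the ring B ketone C19 enolises only at C1, which is also allylic to the C5=C6 alkene; every other aldol mode would give a bridged ring.
3. Ring B: C5=C6 by McMurry coupling of a diketone; C19–C1 by aldol addition of a neopentyl aldehyde to hex-5-en-2-one (terminal alkene = masked C2 ketone).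
4. Ring C on ring D by asymmetric Robinson annulation (C15); C10 and C9 by reductive alkylation; C18 by nitrile-anion alkylation.
5. Order of ring formation: D (purchased) → C (step 4) → B (step 15) → A (step 19).

Key step: step 19

Numbering used below (arbitrary): ring A = C1–C5 (C1 = A/B junction CH, C2 bears methyl C20, C5 = sp2 junction carbon); ring B = C1, C5, C6 (bears methyl C21), C7, C8, C9, C18, C19 (carbinol); ring C = C9, C10, C15, C16, C17, C18; ring D = C10–C15 (C12 bears C22, C23); C24 on C15, C25 on C18. β is the face of the C15 methyl; the target is 1β-H, 2β-H, 9β-H, 10α-H, 15β-CH3, 18α-CH3, 19β-OH.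

Assumption: all reactants that enter without a preparation step are commercial; stereocentres that are destroyed later are carried as mixtures.

Step 1
Reactants: 1 3,3-dimethylcyclohexan-1-one
Product: 3 (±)-2,5,5-trimethylcyclohexan-1-one, via lithium enolate 2 (not isolated)
Conditions: LiN(i-Pr)2, THF, −78 °C; MeI, −78 → 0 °C
Reagents that add atoms: iodomethane, CI
Why: Kinetic enolate alkylation: the amide base removes a C6 proton in preference to the neopentylic C2 proton next to the gem-dimethyl carbon, and the new centre is racemic but is erased in step 3.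

Step 2
Reactants: 3 (±)-2,5,5-trimethylcyclohexan-1-one; 4 (R)-1-phenylethan-1-amine
Product: 5 N-[(1R)-1-phenylethyl]-2,5,5-trimethylcyclohexan-1-imine
Conditions: TsOH (cat.), toluene, reflux, Dean–Stark trap
Reagents that add atoms: none
Why: Acid-catalysed imine condensation with azeotropic removal of water installs the chiral auxiliary and sets no stereocentre of the target.

Step 3
Reactants: 5 N-[(1R)-1-phenylethyl]-2,5,5-trimethylcyclohexan-1-imine; 6 but-3-en-2-one
Product: 8 (2S)-2,5,5-trimethyl-2-(3-oxobutyl)cyclohexan-1-one, via Michael-adduct imine 7 (not isolated)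
Conditions: 6, THF, 40 °C; then AcOH/H2O (1:4), 23 °C
Reagents that add atoms: water, O
Why: Asymmetric Michael addition of a chiral imine through its more substituted secondary enamine tautomer (aza-ene-type transition state): the enone is attacked on the face anti to the phenyl group of the (R)-auxiliary, which should set quaternary C15 as (S), and mild acid then hydrolyses the imine.

Step 4
Reactants: 8 (2S)-2,5,5-trimethyl-2-(3-oxobutyl)cyclohexan-1-one
Product: 9 (4aS)-4a,7,7-trimethyl-4,4a,5,6,7,8-hexahydronaphthalen-2(3H)-one
Conditions: NaOMe, MeOH, 60 °C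
Reagents that add atoms: none
Why: Intramolecular aldol condensation (second stage of the Robinson annulation) closes ring C as the conjugated enone and leaves C15 untouched.

Step 5
Reactants: 9 (4aS)-4a,7,7-trimethyl-4,4a,5,6,7,8-hexahydronaphthalen-2(3H)-one; 10 2-(2-bromoethyl)-2-methyl-1,3-dioxolane
Product: 12 trans-fused ring C/D ketone (C18=O) with the ketal side chain equatorial at C9 (9β-H 10α-H 15β-CH3), via lithium enolate 11 (not isolated)
Conditions: Li, NH3/THF, t-BuOH (1 equiv), −78 °C; isoprene; NH3 removed; 10, HMPA, THF, −78 → 23 °C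
Reagents that add atoms: none
Why: Stork reductive alkylation: axial protonation at C10 gives the trans ring fusion (10α-H anti to the C15 methyl), and the regiodefined C18 enolate is alkylated only at C9, where the side chain should end equatorial because axial approach is blocked by the 1,3-diaxial C15 methyl and the centre is epimerisable.

Step 6
Reactants: 12 trans-fused ring C/D ketone
Product: 13 C18 carbonitrile (both C18 epimers)
Conditions: TosMIC, KOt-Bu, EtOH (2 equiv), DME, 0 → 40 °C
Reagents that add atoms: p-toluenesulfonylmethyl isocyanide, Cc1ccc(cc1)S(=O)(=O)C[N+]#[C-]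
Why: Van Leusen reductive cyanation converts the ketone into the one-carbon-homologated nitrile, and the C18 configuration is irrelevant because this centre is deprotonated in the next step.

Step 7
Reactants: 13 C18 carbonitrile
Product: 15 18α-cyano-18β-(benzyloxymethyl) nitrile, via lithiated nitrile 14 (not isolated)
Conditions: LiN(i-Pr)2, THF, −78 °C; BnOCH2Cl, −78 → 0 °C
Reagents that add atoms: benzyl chloromethyl ether, ClCOCc1ccccc1
Why: Alkylation of a cyclohexanecarbonitrile anion: the planar N-lithio ketenimine is attacked from the equatorial direction, trans to the C9 side chain, so CH2OBn (future C19) becomes equatorial (β) and the nitrile (future C25) axial (α), which sets quaternary C18.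

Step 8
Reactants: 15 18α-cyano-18β-(benzyloxymethyl) nitrile
Product: 16 18α-formyl aldehyde
Conditions: i-Bu2AlH, toluene, −78 → 0 °C; aq. sodium potassium tartrate
Reagents that add atoms: water, O
Why: Partial reduction of the nitrile gives an aluminium imine that is hydrolysed on buffered work-up to the non-enolisable aldehyde, with the ketal intact and no stereocentre affected.

Step 9
Reactants: 16 18α-formyl aldehyde
Product: 18 benzyl ether with the 18α-methyl group (C25), via hydrazone 17 (not isolated)
Conditions: N2H4·H2O, KOH, diethylene glycol, 130 → 200 °C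
Reagents that add atoms: none
Why: Wolff–Kishner reduction (Huang-Minlon procedure) turns the axial formyl group into the C25 methyl, the quaternary centre cannot epimerise, and ketal and benzyl ether are stable to hot alkali.

Step 10
Reactants: 18 benzyl ether with the 18α-methyl group
Product: 19 primary alcohol (C19–OH)
Conditions: H2 (1 atm), Pd/C (10%), EtOAc, 23 °C
Reagents that add atoms: none
Why: Hydrogenolysis of the benzyl ether is clean here because no alkene is present yet.

Step 11
Reactants: 19 primary alcohol
Product: 20 neopentyl aldehyde (C19=O)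
Conditions: Dess–Martin periodinane, NaHCO3, CH2Cl2, 0 → 23 °C
Reagents that add atoms: none
Why: Dess–Martin oxidation gives the non-enolisable aldehyde under buffered conditions that spare the ketal.

Step 12
Reactants: 20 neopentyl aldehyde; 21 hex-5-en-2-one
Product: 23 β-hydroxy ketone (C19 carbinol, C5 ketone, terminal alkene C2=C20), via lithium enolate 22 (not isolated)
Conditions: LiN(i-Pr)2, THF, −78 °C, 21; then 20, −78 °C; aq. NH4Cl
Reagents that add atoms: none
Why: Directed aldol addition: kinetic deprotonation at the methyl group gives the terminal enolate, which adds to the non-enolisable aldehyde to form the C19–C1 bond, and the C19 configuration is inconsequential because C19 is oxidised in step 17.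

Step 13
Reactants: 23 β-hydroxy ketone
Product: 24 tert-butyldimethylsilyl ether
Conditions: t-BuMe2SiOTf, 2,6-lutidine, CH2Cl2, −78 → 0 °C
Reagents that add atoms: tert-butyldimethylsilyl trifluoromethanesulfonate, CC(C)(C)[Si](C)(C)OS(=O)(=O)C(F)(F)F
Why: Silylation with the silyl triflate protects the hindered secondary alcohol so that the aldol cannot revert or bind titanium in step 15.

Step 14
Reactants: 24 tert-butyldimethylsilyl ether
Product: 25 diketone (C5 ketone and C6 methyl ketone)
Conditions: PPTS, acetone/H2O (10:1), 55 °C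
Reagents that add atoms: water, O
Why: Mild acid-catalysed ketal hydrolysis releases the C6 methyl ketone while the hindered secondary silyl ether and the terminal alkene are left in place.

Step 15
Reactants: 25 diketone
Product: 26 ring B cyclooctene silyl ether (tetrasubstituted C5=C6)
Conditions: TiCl3(DME)1.5, Zn–Cu couple, DME, reflux; 25 added over 30 h (final 0.005 M)
Reagents that add atoms: none
Why: Intramolecular McMurry coupling on low-valent titanium closes the eight-membered ring B and places the tetrasubstituted alkene regiospecifically between C5 and C6 (cis by ring constraint), with slow addition favouring cyclisation and silyl ether and alkene being tolerated.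

Step 16
Reactants: 26 ring B cyclooctene silyl ether
Product: 27 homoallylic alcohol
Conditions: n-Bu4NF, THF, 50 °C
Reagents that add atoms: none
Why: Fluoride-mediated desilylation frees the C19 hydroxyl without affecting either alkene.

Step 17
Reactants: 27 homoallylic alcohol
Product: 28 β,γ-unsaturated ketone (C19=O, C5=C6)
Conditions: Dess–Martin periodinane, NaHCO3, CH2Cl2, 0 °C
Reagents that add atoms: none
Why: Buffered Dess–Martin oxidation gives the ketone without double-bond migration, since conjugation is poor in the eight-membered ring and the β,γ-alkene is tetrasubstituted.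

Step 18
Reactants: 28 β,γ-unsaturated ketone
Product: 29 1,6-diketone (C19=O and C2 methyl ketone)
Conditions: PdCl2 (0.1 equiv), CuCl (1 equiv), O2 (1 atm), DMF/H2O (7:1), 23 °C
Reagents that add atoms: water, O
Why: Tsuji–Wacker oxidation converts only the monosubstituted terminal alkene into the methyl ketone (Markovnikov), the tetrasubstituted alkene being inert to divalent palladium.

Step 19
Reactants: 29 1,6-diketone
Product: 31 cross-conjugated dienone (C19=O, C1=C2, C5=C6), via ketol 30 (not isolated)
Conditions: KOH (2 equiv), MeOH, 23 → 50 °C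
Reagents that add atoms: none
Why: Base removes a proton from C1, the only enolisable position of the C19 ketone (C18 is quaternary) and the most acidic one because it is also allylic to C5=C6; the dienolate carbon C1 adds to the C2 methyl ketone and E1cB loss of water from ketol 30 gives the tetrasubstituted C1=C2 enone (intramolecular aldol condensation, closest analogy the cyclisation of octane-2,7-dione to 1-acetyl-2-methylcyclopentene). Ring A closes in the 5-(enolexo)-exo-trig mode. No stereocentre is created: C1 is deliberately returned to sp2 so that C1 and C2 can be set together and relative to C19 in step 21, while C9, C10, C15 and C18 carry no acidic hydrogen and are untouched. The step needs site selectivity among three enolisable positions and two carbonyl groups: attack by C3 or C20 on C19 would have to hit a neopentyl ketone and would give a bridged ring with a bridgehead alkene, and attack through the γ-carbon C6 would need a 5-(enolendo) geometry, so only the C1→C2 closure is open. It also needs the C5=C6 alkene to stay in place, which the substrate secures because the dienolate reacts and is reprotonated at its α-carbon C1 and the ring B alkene is already tetrasubstituted.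

Step 20
Reactants: 31 cross-conjugated dienone
Product: 32 dienol (19β-OH)
Conditions: NaBH4, CeCl3·7H2O, MeOH, −40 → 0 °C
Reagents that add atoms: none
Why: Luche reduction gives 1,2-addition to the hindered enone, and Felkin–Anh control from quaternary C18 (branched C9, tied into ring B, perpendicular to the carbonyl; hydride anti to it over the small C25 methyl, from the periphery of ring B) should give the 19β-alcohol.

Step 21
Reactants: 32 dienol
Product: 33 target CNP0399382.1
Conditions: [Ir(cod)(PCy3)(py)]PF6 (5 mol%), H2 (1 atm), CH2Cl2, 0 → 23 °C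
Reagents that add atoms: none
Why: Hydroxyl-directed hydrogenation: A(1,3) strain with the C20 methyl holds the C19–H bond in the plane of the C1=C2 alkene, so the hydroxyl lies over one face and C18 under the other, and cis delivery of H2 from the hydroxyl face should set 1β-H and 2β-H together, while the tetrasubstituted C5=C6 alkene is only homoallylic and more hindered and should survive.

**Compound list**

1 | 3,3-dimethylcyclohexan-1-one | O=C1CCCC(C)(C)C1 | starting material
2 | lithium 5,5-dimethylcyclohex-1-en-1-olate | [Li]OC1=CCCC(C)(C)C1 | intermediate (not isolated)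
3 | (±)-2,5,5-trimethylcyclohexan-1-one | CC1CCC(C)(C)CC1=O | intermediate
4 | (R)-1-phenylethan-1-amine | C[C@@H](N)c1ccccc1 | starting material
5 | N-[(1R)-1-phenylethyl]-2,5,5-trimethylcyclohexan-1-imine | CC1CCC(C)(C)CC1=N[C@H](C)c1ccccc1 | intermediate
6 | but-3-en-2-one | CC(=O)C=C | starting material
7 | 4-[(1S)-1,4,4-trimethyl-2-{[(1R)-1-phenylethyl]imino}cyclohexyl]butan-2-one | CC(=O)CC[C@]1(C)CCC(C)(C)CC1=N[C@H](C)c1ccccc1 | intermediate (not isolated)
8 | (2S)-2,5,5-trimethyl-2-(3-oxobutyl)cyclohexan-1-one | CC(=O)CC[C@]1(C)CCC(C)(C)CC1=O | intermediate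
9 | (4aS)-4a,7,7-trimethyl-4,4a,5,6,7,8-hexahydronaphthalen-2(3H)-one | O=C1CC[C@]2(C)CCC(C)(C)CC2=C1 | intermediate
10 | 2-(2-bromoethyl)-2-methyl-1,3-dioxolane | CC1(CCBr)OCCO1 | starting material
11 | lithium enolate of the trans-decalone (C9=C18–OLi, 10α-H) | [Li]OC=1CC[C@]2(C)CCC(C)(C)C[C@H]2C=1 | intermediate (not isolated)
12 | trans-fused ring C/D ketone, C9 side chain CH2CH2C(OCH2CH2O)CH3 equatorial | O=C1CC[C@]2(C)CCC(C)(C)C[C@H]2[C@@H]1CCC1(C)OCCO1 | intermediate
13 | C18 carbonitrile (C18 epimers) | N#CC1CC[C@]2(C)CCC(C)(C)C[C@H]2[C@@H]1CCC1(C)OCCO1 | intermediate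
14 | N-lithio ketenimine of 13 | [Li]N=C=C1CC[C@]2(C)CCC(C)(C)C[C@H]2[C@@H]1CCC1(C)OCCO1 | intermediate (not isolated)
15 | 18α-cyano-18β-(benzyloxymethyl) nitrile | C(c1ccccc1)OC[C@@]2(C#N)CC[C@]3(C)CCC(C)(C)C[C@H]3[C@@H]2CCC2(C)OCCO2 | intermediate
16 | 18α-formyl-18β-(benzyloxymethyl) aldehyde | C(c1ccccc1)OC[C@@]2(C=O)CC[C@]3(C)CCC(C)(C)C[C@H]3[C@@H]2CCC2(C)OCCO2 | intermediate
17 | hydrazone of 16 | C(c1ccccc1)OC[C@@]2(C=NN)CC[C@]3(C)CCC(C)(C)C[C@H]3[C@@H]2CCC2(C)OCCO2 | intermediate (not isolated)
18 | 18α-methyl-18β-(benzyloxymethyl) ketal | C(c1ccccc1)OC[C@@]2(C)CC[C@]3(C)CCC(C)(C)C[C@H]3[C@@H]2CCC2(C)OCCO2 | intermediate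
19 | primary alcohol (C19–OH) | OC[C@@]1(C)CC[C@]2(C)CCC(C)(C)C[C@H]2[C@@H]1CCC1(C)OCCO1 | intermediate
20 | neopentyl aldehyde (C19=O) | O=C[C@@]1(C)CC[C@]2(C)CCC(C)(C)C[C@H]2[C@@H]1CCC1(C)OCCO1 | intermediate
21 | hex-5-en-2-one | CC(=O)CCC=C | starting material
22 | lithium hexa-1,5-dien-2-olate | [Li]OC(=C)CCC=C | intermediate (not isolated)
23 | β-hydroxy ketone (C19 epimers) | C=CCCC(=O)CC(O)[C@@]1(C)CC[C@]2(C)CCC(C)(C)C[C@H]2[C@@H]1CCC1(C)OCCO1 | intermediate
24 | tert-butyldimethylsilyl ether of 23 | C=CCCC(=O)CC(O[Si](C)(C)C(C)(C)C)[C@@]1(C)CC[C@]2(C)CCC(C)(C)C[C@H]2[C@@H]1CCC1(C)OCCO1 | intermediate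
25 | diketone (C5 and C6 ketones) | C=CCCC(=O)CC(O[Si](C)(C)C(C)(C)C)[C@@]1(C)CC[C@]2(C)CCC(C)(C)C[C@H]2[C@@H]1CCC(C)=O | intermediate
26 | ring B cyclooctene silyl ether | C/C1=C(\CCC=C)CC(O[Si](C)(C)C(C)(C)C)[C@@]2(C)CC[C@]3(C)CCC(C)(C)C[C@H]3[C@@H]2CC1 | intermediate
27 | homoallylic alcohol | C/C1=C(\CCC=C)CC(O)[C@@]2(C)CC[C@]3(C)CCC(C)(C)C[C@H]3[C@@H]2CC1 | intermediate
28 | β,γ-unsaturated ketone | C/C1=C(\CCC=C)CC(=O)[C@@]2(C)CC[C@]3(C)CCC(C)(C)C[C@H]3[C@@H]2CC1 | intermediate
29 | 1,6-diketone | C/C1=C(\CCC(C)=O)CC(=O)[C@@]2(C)CC[C@]3(C)CCC(C)(C)C[C@H]3[C@@H]2CC1 | intermediate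
30 | ketol (C2 tertiary alcohol, ring A closed) | C/C1=C2\CCC(C)(O)C2C(=O)[C@@]2(C)CC[C@]3(C)CCC(C)(C)C[C@H]3[C@@H]2CC1 | intermediate (not isolated)
31 | cross-conjugated dienone | C/C1=C2\CCC(C)=C2C(=O)[C@@]2(C)CC[C@]3(C)CCC(C)(C)C[C@H]3[C@@H]2CC1 | intermediate
32 | dienol (19β-OH) | C/C1=C2\CCC(C)=C2[C@@H](O)[C@@]2(C)CC[C@]3(C)CCC(C)(C)C[C@H]3[C@@H]2CC1 | intermediate
33 | CNP0399382.1 | C/C1=C2\CC[C@H](C)[C@@H]2[C@@H](O)[C@@]2(C)CC[C@]3(C)CCC(C)(C)C[C@H]3[C@@H]2CC1 | target

**Totals**

Total step count: 21. Longest linear sequence: 21 steps (from 1); the other building blocks enter directly.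

**Steps most likely to fail**

Step 15. Intermolecular coupling, arrest at the pinacol stage or β-elimination of the silyloxy group on the titanium surface may compete with ring closure. The fallback sets out from 25: SmI2 (THF/HMPA, −78 → 23 °C) should effect intramolecular pinacol coupling to the ring B cis-1,2-diol F1. 1,1′-Thiocarbonyldiimidazole (toluene, 110 °C) should convert it into the cyclic thiocarbonate F2. Corey–Winter fragmentation with 1,3-dimethyl-2-phenyl-1,3,2-diazaphospholidine (40 °C) should then give the alkene, and the route is rejoined at 26.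

Step 20. Facial selectivity of hydride delivery may be poor or reversed, because the two flanking groups on C18 differ little in size. The fallback sets out from 31: the same reduction then delivers mainly the 19-epimeric dienol F3, which is separated. Mitsunobu esterification (4-nitrobenzoic acid, PPh3, DIAD, toluene, 0 → 23 °C) should invert it to the 19β 4-nitrobenzoate F4, and methanolysis (K2CO3, MeOH) returns to the route at 32.

Step 21. Chemoselectivity may be lost through reduction of the C5=C6 alkene, or the doubly allylic alcohol may ionise under the acidic iridium hydride. The fallback sets out from 28 and avoids the allylic alcohol altogether. Soft enolisation (t-BuMe2SiOTf, Et3N, CH2Cl2) should give the silyl dienol ether F5. Pd(OAc)2-mediated cycloalkenylation of the silyl enol ether onto the terminal alkene (MeCN, 23 °C) should close ring A to the exo-methylene ketone F6. Heterogeneous hydrogenation (H2, Pd/C, EtOAc) from the face anti to C19 should give the saturated ketone F7, and hydride reduction (NaBH4, CeCl3·7H2O, MeOH) rejoins the route at 33.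

**Further compounds**

F1 | step 15 | ring B cis-5,6-diol silyl ether | CC1(O)C(O)(CCC=C)CC(O[Si](C)(C)C(C)(C)C)[C@@]2(C)CC[C@]3(C)CCC(C)(C)C[C@H]3[C@@H]2CC1
F2 | step 15 | cyclic thiocarbonate of F1 | CC12OC(=S)OC1(CCC=C)CC(O[Si](C)(C)C(C)(C)C)[C@@]1(C)CC[C@]3(C)CCC(C)(C)C[C@H]3[C@@H]1CC2
F3 | step 20 | 19-epimeric dienol (19α-OH) | C/C1=C2\CCC(C)=C2[C@H](O)[C@@]2(C)CC[C@]3(C)CCC(C)(C)C[C@H]3[C@@H]2CC1
F4 | step 20 | 19β 4-nitrobenzoate | C/C1=C2\CCC(C)=C2[C@@H](OC(=O)c4ccc(cc4)[N+](=O)[O-])[C@@]2(C)CC[C@]3(C)CCC(C)(C)C[C@H]3[C@@H]2CC1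
F5 | step 21 | silyl dienol ether of 28 | C/C1=C(\CCC=C)/C=C(O[Si](C)(C)C(C)(C)C)\[C@@]2(C)CC[C@]3(C)CCC(C)(C)C[C@H]3[C@@H]2CC1
F6 | step 21 | exo-methylene ketone (ring A closed, 1β-H) | C/C1=C2\CCC(=C)[C@@H]2C(=O)[C@@]2(C)CC[C@]3(C)CCC(C)(C)C[C@H]3[C@@H]2CC1
F7 | step 21 | saturated ring A ketone (1β-H, 2β-H) | C/C1=C2\CC[C@H](C)[C@@H]2C(=O)[C@@]2(C)CC[C@]3(C)CCC(C)(C)C[C@H]3[C@@H]2CC1
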